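Numbering: each half is a guaianolide (cyclopentane C1–C5, cycloheptane C1/C5–C10, lactone O–C6/C12); primes mark the half whose C2' and C5' are the norbornane bridgeheads. Retrosynthesis: (1) remove H2 from C3'–C4'; (2) cut C2–C2' and C3–C5', an endo Diels–Alder dimerisation of one cyclopentadiene (C2=C3–C4=C5, H-1); (3) return C2=C3 to a C3 ketone; (4) cut C1–C2 and C4=C5 by a (3+2) cycloaddition; (5) cut C1=C10 (metathesis), C7–C8 and C11–C13 (butenolide chemistry).
Enabling feature: the cyclopentene C1–C5 of the unprimed half meets the rest of that half only along the C1–C5 edge of the seven-membered ring. C2–C3–C4(CH3) is therefore a three-carbon unit (an oxyallyl cation, oxygen on C3) and C1=C5 a two-carbon unit (silyl enol ether of the C5 ketone); the C5 oxygen leaves again as silanol to give C4=C5.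
Forward order: lactone ring (from the butenolide), seven-membered ring (ring-closing metathesis), C10 carbinol (epoxidation, reductive opening), cyclopentenone ring ((3+2)), cyclopentadiene, norbornene (dimerisation), hydrogenation.
Stereochemistry: C6 from (S)-5-(hydroxymethyl)furan-2(5H)-one; C7 and C11 by anti 1,2-induction; C10 by catalyst-controlled Shi epoxidation; C1 by β-face attack in the (3+2) step; C2, C3, C2', C5' and the orientation of the C1' bridge by the endo, anti-to-C10 Diels–Alder reaction; C4' by exo-face hydrogenation.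

Key step: step 12

Step 1
Reactants: 1 (S)-5-(hydroxymethyl)furan-2(5H)-one
Product: 2 (S)-5-[(tert-butyldiphenylsilyloxy)methyl]furan-2(5H)-one
Conditions: t-BuPh2SiCl, imidazole, DMF, 0 °C to rt
Reagents that add atoms: tert-butyl(chloro)diphenylsilane, CC(C)(C)[Si](Cl)(c1ccccc1)c1ccccc1
Why: Silyl ether formation at the primary alcohol installs the bulky group that will direct the conjugate addition; no stereocentre is touched.

Step 2
Reactants: 2 (S)-5-[(tert-butyldiphenylsilyloxy)methyl]furan-2(5H)-one; 3 4-bromo-2-methylbut-1-ene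
Product: 5 (4S,5S)-5-[(tert-butyldiphenylsilyloxy)methyl]-4-(3-methylbut-3-en-1-yl)dihydrofuran-2(3H)-one, via (3-methylbut-3-en-1-yl)magnesium bromide 4 (not isolated)
Conditions: 3, Mg, THF, rt; CuBr·SMe2 (10 mol %), then 2, THF, −78 to −40 °C; aq. NH4Cl
Reagents that add atoms: none
Why: Copper-catalysed 1,4-addition of the Grignard reagent to the butenolide should occur anti to the C6 silyloxymethyl group and so set C7 (4,5-trans lactone).

Step 3
Reactants: 5 (4S,5S)-5-[(tert-butyldiphenylsilyloxy)methyl]-4-(3-methylbut-3-en-1-yl)dihydrofuran-2(3H)-one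
Product: 6 (3S,4S,5S)-5-[(tert-butyldiphenylsilyloxy)methyl]-3-methyl-4-(3-methylbut-3-en-1-yl)dihydrofuran-2(3H)-one
Conditions: LiN(iPr)2, THF, −78 °C; MeI, −78 to −40 °C
Reagents that add atoms: iodomethane, CI
Why: Alkylation of the lactone lithium enolate should take place anti to the neighbouring C7 side chain, which sets C11 (S) and completes the all-trans lactone.

Step 4
Reactants: 6 (3S,4S,5S)-5-[(tert-butyldiphenylsilyloxy)methyl]-3-methyl-4-(3-methylbut-3-en-1-yl)dihydrofuran-2(3H)-one
Product: 7 (3S,4S,5S)-5-(hydroxymethyl)-3-methyl-4-(3-methylbut-3-en-1-yl)dihydrofuran-2(3H)-one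
Conditions: Bu4NF, AcOH, THF, 0 °C to rt
Reagents that add atoms: none
Why: Fluoride-mediated desilylation, buffered with acetic acid so that the lactone and its α-centre do not meet a basic alkoxide, should free the primary alcohol.

Step 5
Reactants: 7 (3S,4S,5S)-5-(hydroxymethyl)-3-methyl-4-(3-methylbut-3-en-1-yl)dihydrofuran-2(3H)-one
Product: 8 (2S,3S,4S)-4-methyl-3-(3-methylbut-3-en-1-yl)-5-oxotetrahydrofuran-2-carbaldehyde
Conditions: Dess–Martin periodinane, CH2Cl2, 0 °C to rt
Reagents that add atoms: none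
Why: Dess–Martin oxidation under non-basic conditions should give the α-oxygenated aldehyde without epimerisation at C6.

Step 6
Reactants: 8 (2S,3S,4S)-4-methyl-3-(3-methylbut-3-en-1-yl)-5-oxotetrahydrofuran-2-carbaldehyde; 9 vinylmagnesium bromide
Product: 10 (3S,4S,5S)-5-(1-hydroxyprop-2-en-1-yl)-3-methyl-4-(3-methylbut-3-en-1-yl)dihydrofuran-2(3H)-one, both carbinol epimers
Conditions: 9 (1.2 equiv), THF, −78 °C; aq. NH4Cl
Reagents that add atoms: none
Why: Grignard addition to the aldehyde at low temperature should leave the lactone alone, and the new carbinol centre (C5) need not be controlled because step 9 oxidises it.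

Step 7
Reactants: 10 (3S,4S,5S)-5-(1-hydroxyprop-2-en-1-yl)-3-methyl-4-(3-methylbut-3-en-1-yl)dihydrofuran-2(3H)-one
Product: 11 (3S,3aS,8aS)-8-hydroxy-3,6-dimethyl-3,3a,4,5,8,8a-hexahydro-2H-cyclohepta[b]furan-2-one, both C8 epimers
Conditions: second-generation Grubbs catalyst (H2IMes)(PCy3)Cl2Ru=CHPh (5 mol %), CH2Cl2 (2 mM), 40 °C
Reagents that add atoms: none
Why: Ring-closing olefin metathesis between the vinyl carbinol and the 1,1-disubstituted alkene should close the seven-membered ring as the trisubstituted C1=C10 alkene with loss of ethene; no stereocentre is formed.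

Step 8
Reactants: 11 (3S,3aS,8aS)-8-hydroxy-3,6-dimethyl-3,3a,4,5,8,8a-hexahydro-2H-cyclohepta[b]furan-2-one
Product: 12 (3S,3aS,6S,7R,8aS)-6,7-epoxy-8-hydroxy-3,6-dimethyloctahydro-2H-cyclohepta[b]furan-2-one, both C8 epimers, epoxide oxygen cis to H-8a
Conditions: D-fructose-derived Shi ketone (30 mol %), KHSO5 (as 2KHSO5·KHSO4·K2SO4), K2CO3, Bu4NHSO4, MeCN–CH2(OMe)2–aq. Na2B4O7 buffer (pH 10.5), 0 °C
Reagents that add atoms: potassium peroxymonosulfate, [K+].[O-]S(=O)(=O)OO
Why: Shi asymmetric epoxidation of the trisubstituted alkene is catalyst-controlled, and the spiro transition state of the D-fructose-derived dioxirane should deliver oxygen to the β-face (cis to H-6) of both carbinol epimers, which fixes C10 (S) and C1.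

Step 9
Reactants: 12 (3S,3aS,6S,7R,8aS)-6,7-epoxy-8-hydroxy-3,6-dimethyloctahydro-2H-cyclohepta[b]furan-2-one
Product: 13 (3S,3aS,6S,7S,8aS)-6,7-epoxy-3,6-dimethylhexahydro-2H-cyclohepta[b]furan-2,8(3H)-dione
Conditions: Dess–Martin periodinane, CH2Cl2, 0 °C to rt
Reagents that add atoms: none
Why: Dess–Martin oxidation of the epoxy alcohols should converge both C5 epimers on one α,β-epoxy ketone without touching the epoxide.

Step 10
Reactants: 13 (3S,3aS,6S,7S,8aS)-6,7-epoxy-3,6-dimethylhexahydro-2H-cyclohepta[b]furan-2,8(3H)-dione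
Product: 14 (3S,3aS,6S,8aS)-6-hydroxy-3,6-dimethylhexahydro-2H-cyclohepta[b]furan-2,8(3H)-dione
Conditions: SmI2 (2.1 equiv), THF–MeOH, −90 °C
Reagents that add atoms: none
Why: Reduction of the α,β-epoxy ketone by SmI2 (ketyl formation, cleavage of the C1–O bond, protonation) should give the β-hydroxy ketone with the C10–O bond and its configuration intact, the strained epoxide bond being cleaved faster than the lactone C6–O bond, which lies near the carbonyl plane.

Step 11
Reactants: 14 (3S,3aS,6S,8aS)-6-hydroxy-3,6-dimethylhexahydro-2H-cyclohepta[b]furan-2,8(3H)-dione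
Product: 15 (3S,3aS,6S,8aS)-6-hydroxy-3,6-dimethyl-8-[(triisopropylsilyl)oxy]-3,3a,4,5,6,8a-hexahydro-2H-cyclohepta[b]furan-2-one
Conditions: LiN(SiMe3)2 (2.2 equiv), THF, −78 °C; iPr3SiOSO2CF3 (1.1 equiv); H2O quench
Reagents that add atoms: triisopropylsilyl trifluoromethanesulfonate, CC(C)[Si](OS(=O)(=O)C(F)(F)F)(C(C)C)C(C)C
Why: Alkoxide-directed kinetic deprotonation should remove a C1 methylene proton and not the C6 methine, and the bulky silyl triflate should silylate the enolate oxygen only, since the tertiary alkoxide is too hindered (regioselective silyl enol ether formation).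

Step 12
Reactants: 15 (3S,3aS,6S,8aS)-6-hydroxy-3,6-dimethyl-8-[(triisopropylsilyl)oxy]-3,3a,4,5,6,8a-hexahydro-2H-cyclohepta[b]furan-2-one; 16 3-bromobutan-2-one
Product: 19 (3S,3aS,6S,6aR,9bS)-6-hydroxy-3,6,9-trimethyl-3a,4,5,6,6a,7-hexahydroazuleno[4,5-b]furan-2,8(3H,9bH)-dione, via methyl-substituted oxyallyl cation 17 (not isolated), via cis-fused silyloxy cyclopentanone cycloadduct 18 (not isolated)
Conditions: 16 (3 equiv), Na2CO3, CF3CH2OH, 0 °C to rt; then DBU, CH2Cl2, rt
Reagents that add atoms: none
Why: Na2CO3 in CF3CH2OH dehydrobrominates 16 to the methyl-substituted oxyallyl cation 17; the nucleophilic C1 of enol ether 15 bonds to its unsubstituted terminus (C2), and the enol carbon C4 so formed closes on the silyloxycarbenium carbon C5 to give the cis-fused β-silyloxy ketone 18, from which DBU eliminates iPr3SiOH (E1cB) to leave the C4=C5 enone. The closest known reaction type is the oxyallyl cation (3+2) cycloaddition with enamines, vinyl sulfides and enol ethers (Noyori-type cyclopentenone annulation), run here with the fluoroalcohol–base generation of the cation that is usual for (4+3) and indole (3+2) cycloadditions. The one ring closed is the cyclopentanone C1–C5, formed by a stepwise polar (3+2): intermolecular C1–C2 bond formation, then a 5-(enolendo)-exo-trig closure of C4 onto C5. C1, the only new stereocentre that survives, is controlled by the chair cycloheptene: the cation should add to the β-face, syn to H-6 and to the small pseudo-axial C10–OH (hydrogen bond to the oxyallyl oxygen) and anti to the C6–C7 and C10–C9 ring bonds, which places H-1 α; C4 and C5 are erased by the elimination. The step needs regioselectivity (C1 to the CH2 terminus), carbon over oxygen closure and face selectivity: the first should follow from the hindered C1 next to quaternary C10 and the more substituted enol that results, the second from the robust iPr3Si group, which keeps the oxocarbenium ion intact until the carbon–carbon closure, and the third from the free hydroxyl.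

Step 13
Reactants: 19 (3S,3aS,6S,6aR,9bS)-6-hydroxy-3,6,9-trimethyl-3a,4,5,6,6a,7-hexahydroazuleno[4,5-b]furan-2,8(3H,9bH)-dione
Product: 20 (3S,3aS,6S,6aR,9bS)-6-hydroxy-3,6,9-trimethyl-2-oxo-2,3,3a,4,5,6,6a,9b-octahydroazuleno[4,5-b]furan-8-yl trifluoromethanesulfonate
Conditions: LiN(iPr)2 (2.2 equiv), THF, −78 °C; N-(5-chloropyridin-2-yl)bis(trifluoromethanesulfonimide) (1.1 equiv); H2O quench
Reagents that add atoms: N-(5-chloropyridin-2-yl)bis(trifluoromethanesulfonimide) (Comins' reagent), FC(F)(F)S(=O)(=O)N(c1ccc(Cl)cn1)S(=O)(=O)C(F)(F)F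
Why: Kinetic α'-deprotonation of the enone at C2 and O-sulfonylation of the cross-conjugated lithium dienolate (enol triflate formation) should give the cyclopentadienyl triflate; the hindered tertiary alkoxide should not be triflated and C1 is not touched.

Step 14
Reactants: 20 (3S,3aS,6S,6aR,9bS)-6-hydroxy-3,6,9-trimethyl-2-oxo-2,3,3a,4,5,6,6a,9b-octahydroazuleno[4,5-b]furan-8-yl trifluoromethanesulfonate
Product: 21 (3S,3aS,6S,6aR,9bS)-6-hydroxy-3,6,9-trimethyl-3,3a,4,5,6,6a-hexahydroazuleno[4,5-b]furan-2(9bH)-one (cyclopentadiene monomer, C2=C3 and C4=C5)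
Conditions: Pd(PPh3)4 (5 mol %), Bu3SnH, LiCl, THF, 0 °C to rt
Reagents that add atoms: none
Why: Palladium-catalysed reduction of the enol triflate by tin hydride (oxidative addition, hydride transfer, reductive elimination) should replace OTf by H at room temperature and give the 2,4-diene without moving H-1.

Step 15
Reactants: 21 (3S,3aS,6S,6aR,9bS)-6-hydroxy-3,6,9-trimethyl-3,3a,4,5,6,6a-hexahydroazuleno[4,5-b]furan-2(9bH)-one (two molecules)
Product: 22 endo Diels–Alder dimer of 21 (3',4'-didehydro target, norbornene C3'=C4')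
Conditions: neat, 25 °C, argon, dark, several days
Reagents that add atoms: none
Why: Thermal Diels–Alder dimerisation, in which C2'=C3'–C4'=C5' of one molecule adds to C2=C3 of another through the endo transition state, each on the face anti to C10 (the H-1 face), with C2' bonding to C2 and C5' to C3 as in the biogenetic dimerisation of this diene type, should set C2, C3, C2' and C5'.

Step 16
Reactants: 22 endo Diels–Alder dimer of 21
Product: 23 CNP0182139.2 (target)
Conditions: H2 (1 atm), PtO2, EtOAc, rt
Reagents that add atoms: none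
Why: Catalytic hydrogenation should reduce only the strained trisubstituted norbornene, from its exo face (the endo face is covered by the endo-fused cyclopentene ring, the exo face carries only the C10' hydroxyl), so that the C4' methyl becomes endo (4'R), while the tetrasubstituted C4=C5 alkene and both lactones should remain.

Compound list
1 | (S)-5-(hydroxymethyl)furan-2(5H)-one | OC[C@H]1OC(=O)C=C1 | starting material
2 | (S)-5-[(tert-butyldiphenylsilyloxy)methyl]furan-2(5H)-one | CC(C)(C)[Si](c1ccccc1)(c1ccccc1)OC[C@H]1OC(=O)C=C1 | intermediate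
3 | 4-bromo-2-methylbut-1-ene | CC(=C)CCBr | starting material
4 | (3-methylbut-3-en-1-yl)magnesium bromide | CC(=C)CC[Mg]Br | intermediate
5 | (4S,5S)-5-[(tert-butyldiphenylsilyloxy)methyl]-4-(3-methylbut-3-en-1-yl)dihydrofuran-2(3H)-one (4,5-trans) | CC(C)(C)[Si](c1ccccc1)(c1ccccc1)OC[C@H]1OC(=O)C[C@@H]1CCC(C)=C | intermediate
6 | (3S,4S,5S)-5-[(tert-butyldiphenylsilyloxy)methyl]-3-methyl-4-(3-methylbut-3-en-1-yl)dihydrofuran-2(3H)-one (all-trans) | CC(C)(C)[Si](c1ccccc1)(c1ccccc1)OC[C@H]1OC(=O)[C@@H](C)[C@@H]1CCC(C)=C | intermediate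
7 | (3S,4S,5S)-5-(hydroxymethyl)-3-methyl-4-(3-methylbut-3-en-1-yl)dihydrofuran-2(3H)-one | OC[C@H]1OC(=O)[C@@H](C)[C@@H]1CCC(C)=C | intermediate
8 | (2S,3S,4S)-4-methyl-3-(3-methylbut-3-en-1-yl)-5-oxotetrahydrofuran-2-carbaldehyde | O=C[C@H]1OC(=O)[C@@H](C)[C@@H]1CCC(C)=C | intermediate
9 | vinylmagnesium bromide | C=C[Mg]Br | starting material
10 | (3S,4S,5S)-5-(1-hydroxyprop-2-en-1-yl)-3-methyl-4-(3-methylbut-3-en-1-yl)dihydrofuran-2(3H)-one, both carbinol epimers | C=CC(O)[C@H]1OC(=O)[C@@H](C)[C@@H]1CCC(C)=C | intermediate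
11 | (3S,3aS,8aS)-8-hydroxy-3,6-dimethyl-3,3a,4,5,8,8a-hexahydro-2H-cyclohepta[b]furan-2-one, both C8 epimers | CC1=CC(O)[C@H]2OC(=O)[C@@H](C)[C@@H]2CC1 | intermediate
12 | (3S,3aS,6S,7R,8aS)-6,7-epoxy-8-hydroxy-3,6-dimethyloctahydro-2H-cyclohepta[b]furan-2-one, both C8 epimers, epoxide oxygen cis to H-8a | C[C@@]12O[C@@H]1C(O)[C@H]3OC(=O)[C@@H](C)[C@@H]3CC2 | intermediate
13 | (3S,3aS,6S,7S,8aS)-6,7-epoxy-3,6-dimethylhexahydro-2H-cyclohepta[b]furan-2,8(3H)-dione | C[C@@]12O[C@@H]1C(=O)[C@H]3OC(=O)[C@@H](C)[C@@H]3CC2 | intermediate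
14 | (3S,3aS,6S,8aS)-6-hydroxy-3,6-dimethylhexahydro-2H-cyclohepta[b]furan-2,8(3H)-dione | O=C1[C@H]2OC(=O)[C@@H](C)[C@@H]2CC[C@](C)(O)C1 | intermediate
15 | (3S,3aS,6S,8aS)-6-hydroxy-3,6-dimethyl-8-[(triisopropylsilyl)oxy]-3,3a,4,5,6,8a-hexahydro-2H-cyclohepta[b]furan-2-one | CC(C)[Si](C(C)C)(C(C)C)OC1=C[C@@](C)(O)CC[C@H]2[C@H](C)C(=O)O[C@H]12 | intermediate
16 | 3-bromobutan-2-one (racemic) | CC(Br)C(C)=O | starting material
17 | 1-methyl-2-oxidoallyl cation (oxyallyl zwitterion) | C[CH+]C([O-])=C | intermediate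
18 | cis-fused cycloadduct: 6-hydroxy-3,6,9-trimethyl-9a-[(triisopropylsilyl)oxy]decahydroazuleno[4,5-b]furan-2,8-dione with H-6a and the 9a-silyloxy group both α, C9 epimers | CC1C(=O)C[C@H]2[C@@](C)(O)CC[C@H]3[C@H](C)C(=O)O[C@@H]3[C@@]12O[Si](C(C)C)(C(C)C)C(C)C | intermediate
19 | (3S,3aS,6S,6aR,9bS)-6-hydroxy-3,6,9-trimethyl-3a,4,5,6,6a,7-hexahydroazuleno[4,5-b]furan-2,8(3H,9bH)-dione | CC1=C2[C@H]3OC(=O)[C@@H](C)[C@@H]3CC[C@](C)(O)[C@@H]2CC1=O | intermediate
20 | (3S,3aS,6S,6aR,9bS)-6-hydroxy-3,6,9-trimethyl-2-oxo-2,3,3a,4,5,6,6a,9b-octahydroazuleno[4,5-b]furan-8-yl trifluoromethanesulfonate | CC1=C2[C@H]3OC(=O)[C@@H](C)[C@@H]3CC[C@](C)(O)[C@@H]2C=C1OS(=O)(=O)C(F)(F)F | intermediate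
21 | (3S,3aS,6S,6aR,9bS)-6-hydroxy-3,6,9-trimethyl-3,3a,4,5,6,6a-hexahydroazuleno[4,5-b]furan-2(9bH)-one (cyclopentadiene monomer) | CC1=C2[C@H]3OC(=O)[C@@H](C)[C@@H]3CC[C@](C)(O)[C@@H]2C=C1 | intermediate
22 | endo Diels–Alder dimer of 21 (3',4'-didehydro target, norbornene C3'=C4') | CC1=C2[C@H]3OC(=O)[C@@H](C)[C@@H]3CC[C@](C)(O)[C@@H]2[C@H]2[C@H]3C=C(C)[C@]4([C@@H]3[C@@](C)(O)CC[C@H]3[C@H](C)C(=O)O[C@@H]34)[C@@H]12 | intermediate
23 | CNP0182139.2 (4'R, C4' methyl endo) | CC1=C2[C@H]3OC(=O)[C@@H](C)[C@@H]3CC[C@](C)(O)[C@@H]2[C@H]2[C@H]3C[C@@H](C)[C@]4([C@@H]3[C@@](C)(O)CC[C@H]3[C@H](C)C(=O)O[C@@H]34)[C@@H]12 | target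

Total step count: 16. Longest linear sequence: 16 steps (1 to 23); 3, 9 and 16 are used as purchased.

Steps most likely to fail

Step 12. The oxyallyl cation may be captured at its methyl-bearing terminus, the intermediate may close through oxygen or lose its silyl group before the carbon–carbon closure (interrupted cycloaddition), or the cation may add to the α-face. The fallback is the stepwise phosphonate cyclopentenone annulation and sets out from 14. Double deprotonation with LiN(SiMe3)2 and alkylation at C1 with dimethyl (4-bromo-3-ethoxybut-2-en-2-yl)phosphonate should give the C1-alkylated enol ether phosphonate F1. Dilute HCl in THF should hydrolyse its enol ether to the β-keto phosphonate F2. An intramolecular Horner–Wadsworth–Emmons reaction under LiCl/DBU in MeCN should then close C4=C5, and the route is rejoined at 19.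

Step 11. Deprotonation may turn toward C6, the lithium aldolate may open by retro-aldol reaction before the second deprotonation, or the tertiary alkoxide may be silylated. The fallback sets out from 13 and makes the enolate regiospecifically by reduction instead of deprotonation. SmI2 in THF at −78 °C without a proton source should open the epoxide to the samarium enolate of the C1–C5 position, and iPr3SiOSO2CF3 added to the same flask should silylate it. The route is rejoined at 15, and no new isolated compound is passed (F0).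

Step 10. Reductive cleavage of the lactone C6–O bond (an α-acyloxy ketone) may compete with epoxide opening, or the product may be reduced further. The fallback avoids the epoxide altogether and sets out from 11. Dess–Martin oxidation should give the cycloheptenone F3. Copper-catalysed enantioselective conjugate borylation (B2pin2, CuCl, NaOtBu, a chiral bisphosphine such as QuinoxP* in the enantiomeric form that delivers boron to the β-face, MeOH, THF) should give the β-boryl ketone F4. Oxidation of the carbon–boron bond with NaBO3·4H2O proceeds with retention, and the route is rejoined at 14.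

Further compounds
F1 | step 12 | dimethyl phosphonate enol ether, the C1-alkylated derivative of 14 carrying CH2–C(OEt)=C(CH3)–P(O)(OMe)2 on C1 (H-1 α) | O=C1[C@H]2OC(=O)[C@@H](C)[C@@H]2CC[C@](C)(O)[C@@H]1CC(OCC)=C(C)P(=O)(OC)OC
F2 | step 12 | β-keto phosphonate, the derivative of 14 carrying CH2–C(=O)–CH(CH3)–P(O)(OMe)2 on C1 (H-1 α, both epimers at the phosphonate carbon) | O=C1[C@H]2OC(=O)[C@@H](C)[C@@H]2CC[C@](C)(O)[C@@H]1CC(=O)C(C)P(=O)(OC)OC
F0 | step 11 | none | none
F3 | step 10 | (3S,3aS,8aS)-3,6-dimethyl-3,3a,4,5-tetrahydro-2H-cyclohepta[b]furan-2,8(8aH)-dione | CC1=CC(=O)[C@H]2OC(=O)[C@@H](C)[C@@H]2CC1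
F4 | step 10 | (3S,3aS,8aS)-3,6-dimethyl-6-(4,4,5,5-tetramethyl-1,3,2-dioxaborolan-2-yl)hexahydro-2H-cyclohepta[b]furan-2,8(3H)-dione, boron on the β-face at C6 | O=C1[C@H]2OC(=O)[C@@H](C)[C@@H]2CC[C@](C)(B3OC(C)(C)C(C)(C)O3)C1
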